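(The constants were set for the occasion; no experiment stands behind them.)

The reagent met the substrate in four flasks that differed in how the two went in.

in all of them: time 3.0 s
- noon: substrate 2.0 × 10⁻⁴ M; reagent 1.00 equiv; everything together at the start
- winter: substrate 2.0 × 10⁻⁴ M; reagent 1.00 equiv (fed, over 2.0 s); all else is in the flask from the start; the feed brings no volume worth counting
- dusk: substrate 2.0 × 10⁻⁴ M; reagent 1.00 equiv (in portions, 3, over 2.0 s); first portion at the start, last at 2.0 s
- dawn: substrate 2.0 × 10⁻⁴ M (fed, over 2.0 s); reagent 1.00 equiv; all else is in the flask from the start; the feed brings no volume worth counting

    substrate + reagent → target (k1 = 2500 /M/s)
    substrate + reagent → isomer of the product (k2 = 2660 /M/s)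
    substrate + reagent → second isomer (k3 = 1930 /M/s)

1. the flask that comes out highest in share of target in target plus isomer of the product, or "all alike" when all lie within 1.5 percentage points (noon / winter / dusk / dawn / all alike)
2. share of target in target plus isomer of the product at the end, noon
3. share of target in target plus isomer of the product at the end, winter
4. share of target in target plus isomer of the product at the end, dusk
5. share of target in target plus isomer of the product at the end, dawn

I built my reckoning as a ladder, fastest rung first. On the first rung no clock runs: the step to target goes at 2500 /M/s times c(substrate) times c(reagent), the step to isomer of the product at 2660 /M/s times the same two concentrations, so these cancel and the two rates stand at 1.06 to one at any moment. I therefore carried the branch share, the constant of the step to target over the sum of the constants of the steps to target and to isomer of the product, 48.45%; it is the selectivity factor written as a share. Equal constants split half and half, and that was my zero: these constants put target 1.5 percentage points below it.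

The second rung was the lifetime of substrate against the whole charge, 0.705 s. Then came the dosing, 2.0 s or 2.8 such lifetimes, so I expected winter, dusk and dawn to lag behind noon in how much had reacted. The asked time, 3.0 s, came last, at 4.26 lifetimes. Neither rung enters the cancelled ratio, so I committed to 48.4% for noon, winter, dusk and dawn, with no difference between them.

The forecast gave 48.45% for noon, 48.45% for winter, 48.45% for dusk and 48.45% for dawn, and answered all alike. Its ground was this: "The way of dosing therefore changes how much reacts but not the share".

The simulation gave 48.4% in noon, 48.4% in winter, 48.4% in dusk and 48.4% in dawn, hence all alike, while the substrate left at the end stood at 19% in noon and 30% in dusk. In noon at the end, counted in percent of the substrate charged, 28.5% of target and 30.4% of isomer of the product had formed, and the branch share of their sum is 28.5%. The neighbour of noon with 3.4 × 10⁻⁴ M of substrate made, in percent of its own substrate charged, 33.0% of isomer of the product beside its target; the branch share of their sum is 31.0%, and that flask held 31.0% of target.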